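**Assumption:** the target SMILES has no stereocentres and the two aryl–indole axes carry no configurational descriptor, so the compound is made as drawn with no stereocontrol step.

## Retrosynthetic overview

1. The last bond made is central ring–C3 of the 7-prenylindole, by a proposed acid-triggered ortho-indolylation of a fully substituted p-quinone monoketal. The ketone oxygen becomes the single free OH, so it necessarily sits next to the 7-prenylindole.
2. The monoketal comes from a 4-methoxyphenol (PhI(OAc)2/MeOH). That phenol comes from a 2,5-dimethoxyhydroquinone whose two OH groups are told apart sterically (silylate the open one, methylate the hindered one, desilylate).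
3. The hindered bond to the 2-(tert-prenyl)indole is made early by acid-promoted indole addition to 2,5-dichlorobenzoquinone; both C–Cl are then exchanged for OMe.
4. Indole pieces: 2-(tert-prenyl)indole from indole (3-chloroindole + prenyl-9-BBN); 7-prenylindole from 7-bromoindole (Stille).
5. No ring is built: both indoles and the six-membered carbocycle are bought preformed. The central ring goes quinone → hydroquinone → cyclohexadienone and is re-aromatised in the final step.

## Route

**Step 1**
Reactants: 1, 1H-indole
Product: 2, 3-chloro-1H-indole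
Conditions: NCS, DMF, rt (used directly)
Reagents that add atoms: N-chlorosuccinimide, O=C1CCC(=O)N1Cl
Why: Electrophilic aromatic chlorination at C3, the most nucleophilic indole position.

**Step 2**
Reactants: 2, 3-chloro-1H-indole
Product: 3, 2-(2-methylbut-3-en-2-yl)-1H-indole
Conditions: B-prenyl-9-BBN (made in situ from 9-BBN-H + 3-methylbuta-1,2-diene), Et3N, THF, −78 °C → rt
Reagents that add atoms: B-(3-methylbut-2-en-1-yl)-9-BBN, CC(C)=CCB1C2CCCC1CCC2
Why: Chloroindolenine reverse prenylation (aza-allylboration): boron binds N of the 3H-tautomer, the allyl group transfers through a six-membered transition state with allylic transposition so the CMe2 end bonds to C2, and loss of HCl re-aromatises.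

**Step 3**
Reactants: 3, 2-(2-methylbut-3-en-2-yl)-1H-indole; 4, 2,5-dichloro-1,4-benzoquinone
Product: 5, 2,5-dichloro-3-[2-(2-methylbut-3-en-2-yl)-1H-indol-3-yl]cyclohexa-2,5-diene-1,4-dione
Conditions: conc. HCl (cat.), THF, rt; then DDQ
Reagents that add atoms: none (4 is a reactant; DDQ only removes 2 H)
Why: Acid-promoted conjugate (Friedel–Crafts/Michael) addition of indole C3 to the unsubstituted quinone carbon, a known reaction for 2-substituted indoles, followed by re-oxidation of the hydroquinone adduct.

**Step 4**
Reactants: 5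
Product: 6, 2,5-dimethoxy-3-[2-(2-methylbut-3-en-2-yl)-1H-indol-3-yl]cyclohexa-2,5-diene-1,4-dione
Conditions: NaOMe (2.5 equiv), MeOH/THF, 0 → 40 °C
Reagents that add atoms: sodium methoxide (2 equiv incorporated), [Na+].[O-]C
Why: Both C–Cl are vinylogous acid chlorides and undergo addition–elimination (vinylic substitution) with methoxide.

**Step 5**
Reactants: 6
Product: 7, 2,5-dimethoxy-3-[2-(2-methylbut-3-en-2-yl)-1H-indol-3-yl]benzene-1,4-diol
Conditions: Na2S2O4, EtOAc/H2O, rt, Ar (used directly)
Reagents that add atoms: none
Why: Dithionite reduction of quinone to hydroquinone; alkenes and indole are untouched.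

**Step 6**
Reactants: 7
Product: 8, 3,6-dimethoxy-2-[2-(2-methylbut-3-en-2-yl)-1H-indol-3-yl]-4-[(triisopropylsilyl)oxy]phenol
Conditions: TIPSCl (1.05 equiv), imidazole, DMF, 0 °C, Ar
Reagents that add atoms: triisopropylsilyl chloride, CC(C)[Si](Cl)(C(C)C)C(C)C
Why: Sterically controlled monosilylation: the OH flanked by H and OMe reacts, while the OH wedged between OMe and the 2-tert-alkylindolyl group does not.

**Step 7**
Reactants: 8
Product: 9, 3-{2,3,6-trimethoxy-5-[(triisopropylsilyl)oxy]phenyl}-2-(2-methylbut-3-en-2-yl)-1H-indole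
Conditions: MeI, K2CO3, acetone, 50 °C, Ar
Reagents that add atoms: iodomethane, CI
Why: Williamson O-methylation of the remaining phenol; K2CO3 does not deprotonate the indole N–H, and the aryl TIPS ether survives.

**Step 8**
Reactants: 9
Product: 10, 2,4,5-trimethoxy-3-[2-(2-methylbut-3-en-2-yl)-1H-indol-3-yl]phenol
Conditions: TBAF, AcOH, THF, 0 °C
Reagents that add atoms: none
Why: Fluoride cleavage of the aryl silyl ether, buffered to keep the electron-rich phenoxide from air oxidation.

**Step 9**
Reactants: 10
Product: 11, 2,4,4,5-tetramethoxy-3-[2-(2-methylbut-3-en-2-yl)-1H-indol-3-yl]cyclohexa-2,5-dien-1-one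
Conditions: PhI(OAc)2 (1.05 equiv), dry MeOH, −10 → 0 °C; NaHCO3
Reagents that add atoms: methanol, CO
Why: Iodine(III) oxidative dearomatisation of a p-methoxyphenol: methanol traps the phenoxenium ion at the OMe-bearing para carbon to give the p-quinone monoketal, and the very electron-rich phenol reacts faster than the indole or the alkene.

**Step 10**
Reactants: 12, 7-bromo-1H-indole; 13, tributyl(3-methylbut-2-en-1-yl)stannane
Product: 14, 7-(3-methylbut-2-en-1-yl)-1H-indole
Conditions: Pd(PPh3)4 (5 mol%), DMF, 100 °C
Reagents that add atoms: none (13 is a reactant)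
Why: Stille coupling of an aryl bromide with a prenylstannane, giving mainly the linear (α) prenyl arene and tolerating the free N–H.

**Step 11**
Reactants: 11; 14, 7-(3-methylbut-2-en-1-yl)-1H-indole (1.5 equiv)
Product: 15, Asterriquinol H, 2,4,5-trimethoxy-3-[2-(2-methylbut-3-en-2-yl)-1H-indol-3-yl]-6-[7-(3-methylbut-2-en-1-yl)-1H-indol-3-yl]phenol
Conditions: (PhO)2P(O)OH (10 mol%), HFIP/CH2Cl2 (4:1), 4 Å MS, −20 → 0 °C
Reagents that add atoms: none (MeOH is lost)
Why: Proposed new method: acid/fluoroalcohol ionisation of the strained C4 dimethyl ketal of 11 gives a 2,4,5-trimethoxy-3-indolylphenoxenium (oxocarbenium) ion whose only unsubstituted electrophilic carbon is C6 (α to C=O, SN2′ to the ketal); C3 of the free N–H indole 14, far more nucleophilic than either alkene, adds there and the dienone tautomerises to the phenol, so the carbonyl oxygen becomes the lone OH ortho to the new indole and the surviving ketal oxygen becomes the para OMe; the closest known reaction types are the acid/HFIP-promoted SN2′ biaryl coupling of simple quinone monoacetals with electron-rich arenes and the acid-promoted addition of indoles to haloquinones, neither shown on a pentasubstituted indolyl quinone monoketal with an unprotected 3-H indole to make a hexasubstituted benzene.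

## Compound list

1 | 1H-indole | c1ccc2[nH]ccc2c1 | starting material
2 | 3-chloro-1H-indole | Clc1c[nH]c2ccccc12 | intermediate
3 | 2-(2-methylbut-3-en-2-yl)-1H-indole | C=CC(C)(C)c1cc2ccccc2[nH]1 | intermediate
4 | 2,5-dichloro-1,4-benzoquinone | O=C1C=C(Cl)C(=O)C=C1Cl | starting material
5 | 2,5-dichloro-3-[2-(2-methylbut-3-en-2-yl)-1H-indol-3-yl]cyclohexa-2,5-diene-1,4-dione | O=C1C=C(Cl)C(=O)C(c2c(C(C)(C)C=C)[nH]c3ccccc23)=C1Cl | intermediate
6 | 2,5-dimethoxy-3-[2-(2-methylbut-3-en-2-yl)-1H-indol-3-yl]cyclohexa-2,5-diene-1,4-dione | O=C1C=C(OC)C(=O)C(c2c(C(C)(C)C=C)[nH]c3ccccc23)=C1OC | intermediate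
7 | 2,5-dimethoxy-3-[2-(2-methylbut-3-en-2-yl)-1H-indol-3-yl]benzene-1,4-diol | Oc1cc(OC)c(O)c(-c2c(C(C)(C)C=C)[nH]c3ccccc23)c1OC | intermediate
8 | 3,6-dimethoxy-2-[2-(2-methylbut-3-en-2-yl)-1H-indol-3-yl]-4-[(triisopropylsilyl)oxy]phenol | CC(C)[Si](C(C)C)(C(C)C)Oc1cc(OC)c(O)c(-c2c(C(C)(C)C=C)[nH]c3ccccc23)c1OC | intermediate
9 | 3-{2,3,6-trimethoxy-5-[(triisopropylsilyl)oxy]phenyl}-2-(2-methylbut-3-en-2-yl)-1H-indole | CC(C)[Si](C(C)C)(C(C)C)Oc1cc(OC)c(OC)c(-c2c(C(C)(C)C=C)[nH]c3ccccc23)c1OC | intermediate
10 | 2,4,5-trimethoxy-3-[2-(2-methylbut-3-en-2-yl)-1H-indol-3-yl]phenol | Oc1cc(OC)c(OC)c(-c2c(C(C)(C)C=C)[nH]c3ccccc23)c1OC | intermediate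
11 | 2,4,4,5-tetramethoxy-3-[2-(2-methylbut-3-en-2-yl)-1H-indol-3-yl]cyclohexa-2,5-dien-1-one | O=C1C=C(OC)C(OC)(OC)C(c2c(C(C)(C)C=C)[nH]c3ccccc23)=C1OC | intermediate
12 | 7-bromo-1H-indole | Brc1cccc2cc[nH]c12 | starting material
13 | tributyl(3-methylbut-2-en-1-yl)stannane | CCCC[Sn](CCCC)(CCCC)CC=C(C)C | starting material
14 | 7-(3-methylbut-2-en-1-yl)-1H-indole | CC(C)=CCc1cccc2cc[nH]c12 | intermediate
15 | Asterriquinol H | C=CC(C)(C)c1[nH]c2ccccc2c1-c1c(OC)c(O)c(-c2c[nH]c3c(CC=C(C)C)cccc23)c(OC)c1OC | target

## Summary

Total steps: 11. Longest linear sequence: 10 (1 → 2 → 3 → 5 → 6 → 7 → 8 → 9 → 10 → 11 → 15).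

Steps most likely to fail, each with a fallback:

1. **Step 11 (proposed new indolylation of the quinone monoketal).** Risks are attack of 14 at the OMe-bearing vinylogous-ester carbon, hydrolysis of 11 back to quinone 6, or acid-induced prenyl side reactions. Fallback (known chemistry): add 14 to dichloroquinone 5 by the same acid-promoted indole–quinone addition/DDQ used in step 3. Then NaOMe, Na2S2O4, TIPS on the OH beside the less hindered 7-prenylindolyl, MeI/K2CO3 on the OH beside the 2-tert-prenylindolyl, and TBAF.
2. **Step 9 (PhI(OAc)2 dearomatisation with a free 2,3-disubstituted indole present).** Risks are indole oxidation or over-oxidation to quinone 6. Fallback: avoid the dienone altogether. Protect 10 as its MOM ether, do directed ortho-lithiation/iodination at the one free ring C–H, run a Suzuki–Miyaura coupling with N-Boc-7-prenylindol-3-yl pinacol boronate, then remove MOM and Boc under mild acid.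
3. **Step 6 (regioselective monosilylation of the air-sensitive hydroquinone 7).** Fallback: start from 2,4,5-trimethoxyphenol, where the future free OH is already distinct. Make the TIPS ether, lithiate between the two OMe groups and iodinate, couple with N-Boc-indol-3-yl boronate (Suzuki), remove Boc, reverse-prenylate C2 via the chloroindolenine and prenyl-9-BBN, and desilylate to reach 10.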